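Between 10.0 min and 20.0 min the theta run, at 8 °C, made product at 0.0167 min⁻¹ as a fraction of the charge. The zeta run, at 24 °C and with 0.12 M of partner against 0.030 M, read 0.0147 min⁻¹ between 6.00 min and 15.0 min, slower than theta, though part of that window lies inside its feed.

in all of them: substrate 0.054 M (fed, over 10 min); free catalyst 0.54 mM
- theta: partner 0.030 M; temperature 8 °C; run made earlier
- zeta: partner 0.12 M; temperature 24 °C; run made earlier
- oak: partner 0.0594 M; at 0 °C throughout; time 25 min
- ash: partner 0.0594 M; at 0 °C until 10 min, from then on at 30 °C; time 50 min

| run | time / min | product / % | substrate / % |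
|---|---|---|---|
| theta | 4.00 | 5.0 | 33.5 |
| theta | 10.0 | 19.2 | 78.9 |
| theta | 20.0 | 35.9 | 62.1 |
| theta | 50.0 | 56.4 | 47.1 |
| zeta | 1.33 | 1.3 | 11.0 |
| zeta | 3.00 | 6.7 | 21.9 |
| zeta | 6.00 | 15.6 | 43.2 |
| zeta | 15.0 | 28.8 | 71.4 |

(standard deviation of a reading: 1 percentage point)

- what was read earlier has a scatter of 1 percentage point, one standard deviation
- reactions considered so far: catalyst intermediate C <-> by-product + catalyst intermediate D; catalyst intermediate B <-> catalyst intermediate C; partner + catalyst intermediate A -> catalyst intermediate B; catalyst intermediate D -> free catalyst + product; substrate + free catalyst <-> catalyst intermediate A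
- percentages count the whole charge, also what has not yet gone in

- the winner by amount of product, in percent of the substrate charged; "neither" if no more than 2 percentage points parts them (oak / ash / neither)
- how much product is there at the end, in percent of the substrate charged: oak
- how much product is there at the end, in percent of the substrate charged: ash

The next run takes the charge of oak and ash, and the choice is between stopping cold at 25 min and warming at 10 min and leaving the flask to 50 min. Oak and ash are the same flask up to 10 min, so a dead heat is the zero of the scale: what stands at the change stands in both and cancels. After it, oak has 15.0 min and ash 40.0 min. They end level if ash's average rate after the change is 0.375 of oak's, and this is the tie ratio, the warm rate as a fraction of the cold rate at which the two flasks finish equal.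

The nearest reading of a warm rate against a cold one, with the partner charge differing as well, is zeta against theta, 0.878, which stands above the tie ratio. This reckoning therefore puts ash ahead, provided its rate holds for the whole warm stretch, and it charges the next run as ash.

The forecast differs. It names oak, with 38% for oak and 33% for ash, and its ground is this: “This points to catalyst dying at warmer temperatures”.

The flask gives ash as the winner, with 47.6% for ash against 41.9% for oak.

    catalyst intermediate C ⇌ by-product + catalyst intermediate D (K = 0.0288 M, k = 622 min⁻¹, Ea = 57.0 kJ mol⁻¹, ΔH = −25.0 kJ mol⁻¹)
    catalyst intermediate B ⇌ catalyst intermediate C (K = 0.400, k = 7.60 min⁻¹, Ea = 63.0 kJ mol⁻¹, ΔH = −90.0 kJ mol⁻¹)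
    partner + catalyst intermediate A → catalyst intermediate B (k = 6010 L mol⁻¹ min⁻¹, Ea = 43.0 kJ mol⁻¹)
    catalyst intermediate D → free catalyst + product (k = 8.65 min⁻¹, Ea = 71.0 kJ mol⁻¹)
    substrate + free catalyst ⇌ catalyst intermediate A (K = 3.60 L mol⁻¹, k = 290 L mol⁻¹ min⁻¹, Ea = 47.0 kJ mol⁻¹, ΔH = −59.0 kJ mol⁻¹)
    (constants at 0 °C)

From the 17.0% of product that both flasks held at the change, oak gained 25 percentage points in 15.0 min and ash gained 31 points in 40.0 min. Ash's average rate was therefore 0.461 of oak's, above the tie ratio. A flask with ash's charge and time, held at 0 °C throughout, reaches 69.5%, and its average rate after the change, set against oak's, gives a ratio of 0.791, higher than ash's. Part of what holds ash at 47.6% is the back reaction of by-product with catalyst intermediate D, together with the length of the run: without that back reaction ash gives 95.8%, and left to 500 min it gives >99.9%.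

Readings and results were computed for an exercise.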